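The vessel was closed, stirred and held at one temperature, and starting material turned into target in it.

| flask | starting material | target | time |
|---|---|---|---|
| alpha | 150 mM |  |  |
| theta | 60.0 mM |  |  |
| zeta | 220 mM |  |  |
| epsilon | 150 mM | 45.0 mM | 56 h |

| run | time / h | [target] / mM |
|---|---|---|
| alpha run | 4.3 | 18.7 |
| alpha run | 13 | 42.4 |
| alpha run | 25 | 58.8 |
| alpha run | 39 | 67.4 |
| alpha run | 56 | 70.5 |
| theta run | 4.3 | 9.4 |
| theta run | 13 | 21.9 |
| theta run | 25 | 31.6 |
| theta run | 39 | 35.5 |
| theta run | 56 | 37.5 |
| zeta run | 4.3 | 23.6 |
| zeta run | 13 | 54.8 |
| zeta run | 25 | 75.0 |
| zeta run | 39 | 86.4 |
| zeta run | 56 | 90.7 |

(scatter of a reading: 0.4 mM)

- apparent order in [starting material] of the starting rate, round the charge of the alpha run (the rate where two percent of its starting material have turned into target) (one fixed amount of target, the same in the runs compared)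
- target in the epsilon run at 56 h, as a share of the starting material charged
- which of these the readings show (the product decays / nothing beyond the main steps / two substrates go astray together)

- Overall: starting material -> target.
- Constant volume, constant temperature.
- Readings of a species count what is bound in complexes too.
- An order is taken over about fifteen percent of the charge, up and down.
- A share of target counts the target that was charged too.

I looked for something that stayed constant from run to run. At 56 h the share of the charge found as target fell from 62.5% in the theta run to 47.0% in the alpha run and 41.2% in the zeta run.

Two extreme vessels bracket this. With first-order steps throughout, the vessel is linear, so each curve scales with its charge and the exponent of target made against charge is one. In the other extreme vessel, a loss taking starting material two at a time removes every surplus above some level, target made does not depend on the charge, and that exponent is zero. The real flask lay between them. From the theta and zeta runs at 56 h I read 0.680, the apparent order of target made in the charge. Scaled from the theta run, it gave the alpha charge a share of 46.6%, and the alpha run read 47.0%.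

At 4.3 h the same reckoning gave 0.708, which I took as the order of the starting rate. The exponent went from 0.708 at 4.3 h to 0.680 at 56 h, and I assumed that the target charged was a bystander. The epsilon run has the alpha charge, so I added the alpha share to its charged share and expected 77.0%. Target in the alpha run still rose from 67.4 mM to 70.5 mM late on, so I saw no decay, and the falling share pointed to two substrates going astray together.

The forecast gave 0.6, 76% and two substrates go astray together, reasoning that “A first-order side loss would leave this share constant”, and my order was higher.

The flask gave 0.71, 77.2% and two substrates go astray together.

    2 starting material ⇌ substrate dimer, settled at all times (5.440 M⁻¹)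
    starting material → target (0.06300 h⁻¹)
    2 starting material → homo dimer (0.8568 M⁻¹ h⁻¹)

Beyond the target charged, the epsilon run made 47.2% of its charge, and the exponent, scaled down from the zeta run to that charge, gives 46.6%. For target made, the exponent puts the zeta run at 1.30 times the alpha run. The rate of the zeta run, where two percent of the alpha charge had turned into target, stood at 1.3 times that of the alpha run.

The earlier runs and the new flask are calculated for an exercise; noise was put on by code.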